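**Retrosynthetic overview**

- Feature: C2 of the dihydrofuran ring carries both the ring oxygen O1 and the α-carbon of the propenal unit. O1–C2 and Cα–C(=O) are therefore the two bonds that an oxygen nucleophile and a one-carbon carbonyl unit add across the proximal double bond of an allene attached to C3.
- Target ⇒ (two O-tigloylations, desilylation, ester → allylic alcohol → aldehyde) methyl 2-(3-silyloxy-2,3-dihydrobenzofuran-2-yl)acrylate.
- Acrylate ⇒ (O1–C2 and Cα–C(=O) by oxypalladation/methoxycarbonylation; the only ring-forming step, closing the dihydrofuran ring onto the purchased benzene ring) ortho-(1-silyloxybuta-2,3-dienyl)phenol + CO + MeOH.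
- Allenyl phenol ⇒ (Crabbé homologation) propargylic silyl ether ⇒ (enantioselective alkynylation, sets C3) salicylaldehyde silyl ether ⇒ (Br–Li exchange/DMF; CBS reduction, sets the side-chain center) 3'-bromo-4'-hydroxyacetophenone.

Key step: step 10

Assumption: the binaphthol–Ti(OiPr)4 alkynylzinc addition is taken to follow the facial sense of dialkylzinc additions with the same catalyst, so (R)-1,1'-bi-2-naphthol is specified for Re-face delivery; the configuration of the propargylic alcohol is to be checked as its Mosher esters before scale-up.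

**Route**

Step 1
Reactants: 1 3'-bromo-4'-hydroxyacetophenone
Product: 2 1-[3-bromo-4-(triisopropylsilyloxy)phenyl]ethan-1-one
Conditions: TIPSCl, imidazole, DMF, rt
Reagents that add atoms: chlorotriisopropylsilane (TIPSCl), CC(C)[Si](Cl)(C(C)C)C(C)C
Why: Imidazole-promoted O-silylation of the acidic phenol (Corey silylation) should be clean, and the bulky aryl triisopropylsilyl ether is chosen because it withstands organolithium, carbonate/methanol and hot amine/copper conditions, is slow to undergo the 1,3 oxygen-to-carbon silyl shift in an ortho-lithiated ring, and is cleaved by fluoride well before an alkyl TBS ether.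

Step 2
Reactants: 2 1-[3-bromo-4-(triisopropylsilyloxy)phenyl]ethan-1-one
Product: 3 (R)-1-[3-bromo-4-(triisopropylsilyloxy)phenyl]ethan-1-ol
Conditions: (S)-1-methyl-3,3-diphenyltetrahydro-1H,3H-pyrrolo[1,2-c][1,3,2]oxazaborole (the (S)-methyl CBS catalyst, 10 mol%), BH3·SMe2, THF, 0 °C; MeOH quench
Reagents that add atoms: none
Why: Corey–Bakshi–Shibata reduction of an aryl methyl ketone, in which the (S)-oxazaborolidine–borane complex delivers hydride to the Si face with the aryl group as the large substituent, should set the side-chain stereocenter as R with high enantiomeric excess while the aryl bromide and the silyl ether are inert to borane.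

Step 3
Reactants: 3 (R)-1-[3-bromo-4-(triisopropylsilyloxy)phenyl]ethan-1-ol
Product: 4 [2-bromo-4-[(R)-1-(tert-butyldimethylsilyloxy)ethyl]phenoxy]triisopropylsilane
Conditions: TBSCl, imidazole, DMF, rt
Reagents that add atoms: tert-butylchlorodimethylsilane (TBSCl), CC(C)(C)[Si](C)(C)Cl
Why: Standard imidazole-promoted silylation of a secondary benzylic alcohol takes place at oxygen, so no bond to the stereocenter is broken and the carbinol is masked for the organometallic steps that follow.

Step 4
Reactants: 4 [2-bromo-4-[(R)-1-(tert-butyldimethylsilyloxy)ethyl]phenoxy]triisopropylsilane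
Product: 6 5-[(R)-1-(tert-butyldimethylsilyloxy)ethyl]-2-(triisopropylsilyloxy)benzaldehyde, via aryllithium 5 (not isolated)
Conditions: t-BuLi (2.1 equiv), Et2O, −78 °C; then DMF, −78 → 0 °C; H2O
Reagents that add atoms: N,N-dimethylformamide (DMF), CN(C)C=O
Why: Bromine–lithium exchange with two equivalents of t-BuLi is faster at −78 °C than any deprotonation or silyl migration, and formylation of the aryllithium with DMF (Bouveault aldehyde synthesis) should give the salicylaldehyde silyl ether without touching the benzylic stereocenter.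

Step 5
Reactants: 6 5-[(R)-1-(tert-butyldimethylsilyloxy)ethyl]-2-(triisopropylsilyloxy)benzaldehyde; 7 ethynyltrimethylsilane
Product: 8 (S)-1-[5-[(R)-1-(tert-butyldimethylsilyloxy)ethyl]-2-(triisopropylsilyloxy)phenyl]-3-(trimethylsilyl)prop-2-yn-1-ol
Conditions: 7, Et2Zn, Cy2NH (5 mol%), Et2O, rt; then (R)-1,1'-bi-2-naphthol (40 mol%), Ti(OiPr)4; then 6, rt; H2O
Reagents that add atoms: none
Why: The binaphthol–Ti(OiPr)4-catalysed addition of an alkynylzinc reagent to an aromatic aldehyde is a catalyst-controlled enantioselective alkynylation, so the (R)-ligand should deliver the alkyne to the Re face of the aldehyde and set the new carbinol center (S by the CIP rules because the silylalkynyl group outranks the aryl group) independently of the remote side-chain center.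

Step 6
Reactants: 8 (S)-1-[5-[(R)-1-(tert-butyldimethylsilyloxy)ethyl]-2-(triisopropylsilyloxy)phenyl]-3-(trimethylsilyl)prop-2-yn-1-ol
Product: 9 [2-[(S)-1-(tert-butyldimethylsilyloxy)-3-(trimethylsilyl)prop-2-ynyl]-4-[(R)-1-(tert-butyldimethylsilyloxy)ethyl]phenoxy]triisopropylsilane
Conditions: TBSOTf, 2,6-lutidine, CH2Cl2, −78 → 0 °C
Reagents that add atoms: tert-butyldimethylsilyl trifluoromethanesulfonate (TBSOTf), CC(C)(C)[Si](C)(C)OS(=O)(=O)C(F)(F)F
Why: Silylation of the hindered secondary propargylic benzylic alcohol with the reactive silyl triflate and a non-nucleophilic base should be complete at low temperature and keeps the future C3 oxygen from taking part in the palladium step.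

Step 7
Reactants: 9 [2-[(S)-1-(tert-butyldimethylsilyloxy)-3-(trimethylsilyl)prop-2-ynyl]-4-[(R)-1-(tert-butyldimethylsilyloxy)ethyl]phenoxy]triisopropylsilane
Product: 10 [2-[(R)-1-(tert-butyldimethylsilyloxy)prop-2-ynyl]-4-[(R)-1-(tert-butyldimethylsilyloxy)ethyl]phenoxy]triisopropylsilane
Conditions: K2CO3 (0.2 equiv), MeOH/THF, 0 °C
Reagents that add atoms: none
Why: Catalytic methoxide cleaves the alkynyl C–Si bond (protodesilylation of a silylalkyne) much faster than it attacks the bulky aryl triisopropylsilyl ether or the alkyl TBS ethers at 0 °C, and the descriptor of the propargylic center changes from S to R only because the terminal alkyne now ranks below the aryl group.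

Step 8
Reactants: 10 [2-[(R)-1-(tert-butyldimethylsilyloxy)prop-2-ynyl]-4-[(R)-1-(tert-butyldimethylsilyloxy)ethyl]phenoxy]triisopropylsilane
Product: 11 [2-[(R)-1-(tert-butyldimethylsilyloxy)buta-2,3-dienyl]-4-[(R)-1-(tert-butyldimethylsilyloxy)ethyl]phenoxy]triisopropylsilane
Conditions: CuI (0.5 equiv), (CH2O)n, Cy2NH, 1,4-dioxane, reflux
Reagents that add atoms: paraformaldehyde (formaldehyde unit), C=O
Why: Crabbé homologation in its CuI/dicyclohexylamine variant should convert the terminal alkyne through a Mannich propargylic amine and copper-mediated 1,5-hydride transfer into the terminal allene without involving the adjacent silyloxy-bearing stereocenter, and the phenol is kept silylated here because a free phenol would be aminomethylated under these Mannich conditions.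

Step 9
Reactants: 11 [2-[(R)-1-(tert-butyldimethylsilyloxy)buta-2,3-dienyl]-4-[(R)-1-(tert-butyldimethylsilyloxy)ethyl]phenoxy]triisopropylsilane
Product: 12 2-[(R)-1-(tert-butyldimethylsilyloxy)buta-2,3-dienyl]-4-[(R)-1-(tert-butyldimethylsilyloxy)ethyl]phenol
Conditions: Bu4NF (1.1 equiv), AcOH (1.1 equiv), THF, 0 °C
Reagents that add atoms: none
Why: Fluoride-mediated desilylation is much faster for the aryl silyl ether (phenoxide leaving group) than for the two secondary alkyl TBS ethers, and buffering with acetic acid keeps the liberated phenol from standing as its phenoxide, so that neither quinone methide formation nor silyl migration is expected.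

Step 10
Reactants: 12 2-[(R)-1-(tert-butyldimethylsilyloxy)buta-2,3-dienyl]-4-[(R)-1-(tert-butyldimethylsilyloxy)ethyl]phenol; 13 carbon monoxide; 14 methanol
Product: 17 methyl 2-[(2R,3S)-3-(tert-butyldimethylsilyloxy)-5-[(R)-1-(tert-butyldimethylsilyloxy)ethyl]-2,3-dihydrobenzofuran-2-yl]acrylate, via vinylpalladium chloride 15 (not isolated), via acylpalladium chloride 16 (not isolated)
Conditions: PdCl2(MeCN)2 (10 mol%), CuCl2 (2.5 equiv), NaOAc (3 equiv), CO (1 atm), MeOH, 0 °C → rt
Reagents that add atoms: none
Why: PdCl2 coordinates the proximal double bond of the allene in 12, the phenol oxygen adds anti to palladium at the proximal allene carbon to form O1–C2 and the vinylpalladium chloride 15 at the former central carbon, CO inserts to give the acylpalladium chloride 16, and methanolysis releases ester 17 with zerovalent palladium, which CuCl2 returns to divalent palladium while NaOAc takes up the HCl. The closest known reaction is the oxypalladation–methoxycarbonylation of 4,5-dienols to 2-(1-methoxycarbonylvinyl)tetrahydrofurans under PdCl2/CuCl2/CO/MeOH, together with the Wacker-type cyclisation–carbonylation of ortho-alkenyl phenols, and the alternative course through addition of a methoxycarbonylpalladium species to the central carbon followed by attack of the phenol on the resulting allylpalladium leads to the same product. The dihydrofuran ring closes in the 5-exo-trig mode at the proximal sp2 carbon of the allene. The new C2 stereocenter is set by the existing C3 center, because the palladium-bound allene turns away from the bulky C3 silyloxy group in the closing conformer, which should place the C2 substituent trans to the C3 oxygen (2R; the C3 descriptor changes from R to S only through the change of priorities). The step needs attack at the proximal and not the terminal allene carbon, which the tether secures because the terminal carbon would require a seven-membered ring, and it needs the phenol to be the only oxygen nucleophile, which the two TBS ethers secure. The acetate buffer is included because the benzylic silyl ethers ortho and para to the ring oxygen would not survive the HCl that the unbuffered copper system releases.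

Step 11
Reactants: 17 methyl 2-[(2R,3S)-3-(tert-butyldimethylsilyloxy)-5-[(R)-1-(tert-butyldimethylsilyloxy)ethyl]-2,3-dihydrobenzofuran-2-yl]acrylate
Product: 18 2-[(2R,3S)-3-(tert-butyldimethylsilyloxy)-5-[(R)-1-(tert-butyldimethylsilyloxy)ethyl]-2,3-dihydrobenzofuran-2-yl]prop-2-en-1-ol
Conditions: i-Bu2AlH (2.5 equiv), CH2Cl2, −78 °C; aqueous potassium sodium tartrate
Reagents that add atoms: none
Why: i-Bu2AlH at −78 °C reduces the conjugated methyl ester by 1,2-hydride addition to the allylic alcohol, and the silyl ethers, the aryl ether and the existing stereocenters are untouched under these non-basic conditions.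

Step 12
Reactants: 18 2-[(2R,3S)-3-(tert-butyldimethylsilyloxy)-5-[(R)-1-(tert-butyldimethylsilyloxy)ethyl]-2,3-dihydrobenzofuran-2-yl]prop-2-en-1-ol
Product: 19 2-[(2R,3S)-3-(tert-butyldimethylsilyloxy)-5-[(R)-1-(tert-butyldimethylsilyloxy)ethyl]-2,3-dihydrobenzofuran-2-yl]prop-2-enal
Conditions: MnO2 (excess), CH2Cl2, rt
Reagents that add atoms: none
Why: MnO2 oxidises allylic alcohols selectively under neutral heterogeneous conditions, so the 2-substituted propenal should form without epimerisation at C2 or migration of the double bond.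

Step 13
Reactants: 19 2-[(2R,3S)-3-(tert-butyldimethylsilyloxy)-5-[(R)-1-(tert-butyldimethylsilyloxy)ethyl]-2,3-dihydrobenzofuran-2-yl]prop-2-enal
Product: 20 2-[(2R,3S)-3-hydroxy-5-[(R)-1-hydroxyethyl]-2,3-dihydrobenzofuran-2-yl]prop-2-enal
Conditions: HF·pyridine, pyridine, THF, 0 °C → rt
Reagents that add atoms: none
Why: Pyridine-buffered HF·pyridine cleaves secondary TBS ethers by fluoride attack at silicon (fluoride desilylation) under weakly acidic, non-basic conditions, which should spare the enal and should not ionise the benzylic C–O bonds, so that C3 and the side-chain carbinol keep their configuration.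

Step 14
Reactants: 21 tiglic acid, (E)-2-methylbut-2-enoic acid (two molecules condense)
Product: 22 tiglic anhydride, (E)-2-methylbut-2-enoic anhydride
Conditions: 21 (2 equiv), N,N'-dicyclohexylcarbodiimide (1 equiv), CH2Cl2, 0 °C → rt; filtration
Reagents that add atoms: tiglic acid (the second molecule of 21), C/C=C(\C)C(=O)O
Why: Carbodiimide-mediated dehydration, in which the O-acylisourea formed from one molecule of the acid is attacked at its carbonyl carbon by a second molecule of the acid, gives the symmetric anhydride with both E double bonds unchanged, and the urea that takes up the water is removed by filtration.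

Step 15
Reactants: 20 2-[(2R,3S)-3-hydroxy-5-[(R)-1-hydroxyethyl]-2,3-dihydrobenzofuran-2-yl]prop-2-enal; 22 tiglic anhydride
Product: 23 (R)-1-[(2R,3S)-3-[(E)-2-methylbut-2-enoyloxy]-2-(3-oxoprop-1-en-2-yl)-2,3-dihydrobenzofuran-5-yl]ethyl (E)-2-methylbut-2-enoate (CNP0292799.1)
Conditions: 22 (4 equiv), 4-(dimethylamino)pyridine (0.3 equiv), pyridine, CH2Cl2, 0 °C → rt
Reagents that add atoms: tiglic anhydride (a second molecule of 22, since each hydroxyl takes its acyl group from one molecule of anhydride), C/C=C(\C)C(=O)OC(=O)/C(C)=C/C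
Why: Acyl transfer from the anhydride catalysed by 4-(dimethylamino)pyridine (Steglich-type esterification) acylates both secondary benzylic alcohols at oxygen with retention at carbon, one molecule of anhydride being consumed per hydroxyl, and the anhydride is preferred to the acid chloride because no vinylketene pathway can deconjugate or isomerise the tigloyl group.

**Compound list**

1 | 3'-bromo-4'-hydroxyacetophenone | CC(=O)c1ccc(O)c(Br)c1 | starting material
2 | 1-[3-bromo-4-(triisopropylsilyloxy)phenyl]ethan-1-one | CC(=O)c1ccc(O[Si](C(C)C)(C(C)C)C(C)C)c(Br)c1 | intermediate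
3 | (R)-1-[3-bromo-4-(triisopropylsilyloxy)phenyl]ethan-1-ol | Brc1cc([C@@H](C)O)ccc1O[Si](C(C)C)(C(C)C)C(C)C | intermediate
4 | [2-bromo-4-[(R)-1-(tert-butyldimethylsilyloxy)ethyl]phenoxy]triisopropylsilane | Brc1cc([C@@H](C)O[Si](C)(C)C(C)(C)C)ccc1O[Si](C(C)C)(C(C)C)C(C)C | intermediate
5 | [5-[(R)-1-(tert-butyldimethylsilyloxy)ethyl]-2-(triisopropylsilyloxy)phenyl]lithium (not isolated) | [Li]c1cc([C@@H](C)O[Si](C)(C)C(C)(C)C)ccc1O[Si](C(C)C)(C(C)C)C(C)C | intermediate
6 | 5-[(R)-1-(tert-butyldimethylsilyloxy)ethyl]-2-(triisopropylsilyloxy)benzaldehyde | O=Cc1cc([C@@H](C)O[Si](C)(C)C(C)(C)C)ccc1O[Si](C(C)C)(C(C)C)C(C)C | intermediate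
7 | ethynyltrimethylsilane | C[Si](C)(C)C#C | starting material
8 | (S)-1-[5-[(R)-1-(tert-butyldimethylsilyloxy)ethyl]-2-(triisopropylsilyloxy)phenyl]-3-(trimethylsilyl)prop-2-yn-1-ol | C[Si](C)(C)C#C[C@@H](O)c1cc([C@@H](C)O[Si](C)(C)C(C)(C)C)ccc1O[Si](C(C)C)(C(C)C)C(C)C | intermediate
9 | [2-[(S)-1-(tert-butyldimethylsilyloxy)-3-(trimethylsilyl)prop-2-ynyl]-4-[(R)-1-(tert-butyldimethylsilyloxy)ethyl]phenoxy]triisopropylsilane | C[Si](C)(C)C#C[C@@H](O[Si](C)(C)C(C)(C)C)c1cc([C@@H](C)O[Si](C)(C)C(C)(C)C)ccc1O[Si](C(C)C)(C(C)C)C(C)C | intermediate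
10 | [2-[(R)-1-(tert-butyldimethylsilyloxy)prop-2-ynyl]-4-[(R)-1-(tert-butyldimethylsilyloxy)ethyl]phenoxy]triisopropylsilane | C#C[C@@H](O[Si](C)(C)C(C)(C)C)c1cc([C@@H](C)O[Si](C)(C)C(C)(C)C)ccc1O[Si](C(C)C)(C(C)C)C(C)C | intermediate
11 | [2-[(R)-1-(tert-butyldimethylsilyloxy)buta-2,3-dienyl]-4-[(R)-1-(tert-butyldimethylsilyloxy)ethyl]phenoxy]triisopropylsilane | C=C=C[C@@H](O[Si](C)(C)C(C)(C)C)c1cc([C@@H](C)O[Si](C)(C)C(C)(C)C)ccc1O[Si](C(C)C)(C(C)C)C(C)C | intermediate
12 | 2-[(R)-1-(tert-butyldimethylsilyloxy)buta-2,3-dienyl]-4-[(R)-1-(tert-butyldimethylsilyloxy)ethyl]phenol | C=C=C[C@@H](O[Si](C)(C)C(C)(C)C)c1cc([C@@H](C)O[Si](C)(C)C(C)(C)C)ccc1O | intermediate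
13 | carbon monoxide | [C-]#[O+] | starting material
14 | methanol | CO | starting material
15 | chloro[1-[trans-3-(tert-butyldimethylsilyloxy)-5-[(R)-1-(tert-butyldimethylsilyloxy)ethyl]-2,3-dihydrobenzofuran-2-yl]vinyl]palladium, ring configuration as in 17, further ligands omitted (not isolated) | C=C([Pd]Cl)[C@H]1Oc2ccc([C@@H](C)O[Si](C)(C)C(C)(C)C)cc2[C@@H]1O[Si](C)(C)C(C)(C)C | intermediate
16 | chloro[2-[trans-3-(tert-butyldimethylsilyloxy)-5-[(R)-1-(tert-butyldimethylsilyloxy)ethyl]-2,3-dihydrobenzofuran-2-yl]acryloyl]palladium, ring configuration as in 17, further ligands omitted (not isolated) | C=C(C(=O)[Pd]Cl)[C@H]1Oc2ccc([C@@H](C)O[Si](C)(C)C(C)(C)C)cc2[C@@H]1O[Si](C)(C)C(C)(C)C | intermediate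
17 | methyl 2-[(2R,3S)-3-(tert-butyldimethylsilyloxy)-5-[(R)-1-(tert-butyldimethylsilyloxy)ethyl]-2,3-dihydrobenzofuran-2-yl]acrylate | C=C(C(=O)OC)[C@H]1Oc2ccc([C@@H](C)O[Si](C)(C)C(C)(C)C)cc2[C@@H]1O[Si](C)(C)C(C)(C)C | intermediate
18 | 2-[(2R,3S)-3-(tert-butyldimethylsilyloxy)-5-[(R)-1-(tert-butyldimethylsilyloxy)ethyl]-2,3-dihydrobenzofuran-2-yl]prop-2-en-1-ol | C=C(CO)[C@H]1Oc2ccc([C@@H](C)O[Si](C)(C)C(C)(C)C)cc2[C@@H]1O[Si](C)(C)C(C)(C)C | intermediate
19 | 2-[(2R,3S)-3-(tert-butyldimethylsilyloxy)-5-[(R)-1-(tert-butyldimethylsilyloxy)ethyl]-2,3-dihydrobenzofuran-2-yl]prop-2-enal | C=C(C=O)[C@H]1Oc2ccc([C@@H](C)O[Si](C)(C)C(C)(C)C)cc2[C@@H]1O[Si](C)(C)C(C)(C)C | intermediate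
20 | 2-[(2R,3S)-3-hydroxy-5-[(R)-1-hydroxyethyl]-2,3-dihydrobenzofuran-2-yl]prop-2-enal | C=C(C=O)[C@H]1Oc2ccc([C@@H](C)O)cc2[C@@H]1O | intermediate
21 | tiglic acid, (E)-2-methylbut-2-enoic acid | C/C=C(\C)C(=O)O | starting material
22 | tiglic anhydride, (E)-2-methylbut-2-enoic anhydride | C/C=C(\C)C(=O)OC(=O)/C(C)=C/C | intermediate
23 | (R)-1-[(2R,3S)-3-[(E)-2-methylbut-2-enoyloxy]-2-(3-oxoprop-1-en-2-yl)-2,3-dihydrobenzofuran-5-yl]ethyl (E)-2-methylbut-2-enoate | C=C(C=O)[C@H]1Oc2ccc([C@@H](C)OC(=O)/C(C)=C/C)cc2[C@@H]1OC(=O)/C(C)=C/C | target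

**Step count**

Total step count: 15. Longest linear sequence: 14 steps (steps 1–13 and 15, from 1 to 23); step 14 is a one-step branch.

**Steps most likely to fail**

Step 10. The ring closure may discriminate poorly between the two faces of the allene, giving a cis/trans mixture at C2. The vinylpalladium intermediate may be protonated before carbon monoxide inserts. The free phenol and the benzylic silyl ethers may be degraded by the copper oxidant and the acid it releases. Fallback: setting out from 12, iodoetherification with N-iodosuccinimide in CH2Cl2 at −20 °C closes the same ring by 5-exo attack of the phenol at the proximal allene carbon and should give (2S,3S)-3-(tert-butyldimethylsilyloxy)-5-[(R)-1-(tert-butyldimethylsilyloxy)ethyl]-2-(1-iodovinyl)-2,3-dihydrobenzofuran F1, the trans isomer, from which any cis isomer can be removed by chromatography. Methoxycarbonylation of this vinyl iodide (PdCl2(PPh3)2 as precatalyst for zerovalent palladium, CO at 1 atm, MeOH, Et3N, 50 °C) then gives 17, where the route is rejoined. Ring closure and carbonylation are separated in this way, the carbonylation needs no oxidant and the medium is basic.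

Step 5. The bulky ortho silyloxy group may slow the addition and erode the enantioselectivity, or the facial sense may be opposite to the one assumed. Fallback: setting out from 6, addition of lithium (trimethylsilyl)acetylide (from 7 and n-BuLi, THF, −78 °C) gives 1-[5-[(R)-1-(tert-butyldimethylsilyloxy)ethyl]-2-(triisopropylsilyloxy)phenyl]-3-(trimethylsilyl)prop-2-yn-1-ol as a mixture of carbinol epimers F2. Oxidation with MnO2 in CH2Cl2 gives 1-[5-[(R)-1-(tert-butyldimethylsilyloxy)ethyl]-2-(triisopropylsilyloxy)phenyl]-3-(trimethylsilyl)prop-2-yn-1-one F3. Midland reduction of the ynone with (S)-Alpine-Borane (B-isopinocampheyl-9-borabicyclo[3.3.1]nonane from (−)-α-pinene), in which the alkyne takes the part of the small group, should then give 8, where the route is rejoined; the enantiomeric reagent would be taken if the Mosher analysis showed the opposite sense.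

Step 15. The nucleophilic catalyst and the base may add to the unhindered 2-substituted propenal, or may trigger loss of the C3 acyloxy group toward the aromatic benzofuran, and the hindered C3 alcohol may acylate slowly; the fluoride step before it exposes the same enal. Fallback: setting out from 18, the primary allylic alcohol is masked with levulinic acid, N,N'-dicyclohexylcarbodiimide and 4-(dimethylamino)pyridine as 2-[(2R,3S)-3-(tert-butyldimethylsilyloxy)-5-[(R)-1-(tert-butyldimethylsilyloxy)ethyl]-2,3-dihydrobenzofuran-2-yl]allyl 4-oxopentanoate F4. HF·pyridine then cleaves both TBS ethers to 2-[(2R,3S)-3-hydroxy-5-[(R)-1-hydroxyethyl]-2,3-dihydrobenzofuran-2-yl]allyl 4-oxopentanoate F5. Acylation with 22 and 4-(dimethylamino)pyridine gives (R)-1-[(2R,3S)-3-[(E)-2-methylbut-2-enoyloxy]-2-[3-(4-oxopentanoyloxy)prop-1-en-2-yl]-2,3-dihydrobenzofuran-5-yl]ethyl (E)-2-methylbut-2-enoate F6. Hydrazine acetate in pyridine/AcOH removes the levulinate to give (R)-1-[(2R,3S)-2-(3-hydroxyprop-1-en-2-yl)-3-[(E)-2-methylbut-2-enoyloxy]-2,3-dihydrobenzofuran-5-yl]ethyl (E)-2-methylbut-2-enoate F7, and MnO2 in CH2Cl2 oxidises this allylic alcohol to 23. The enal is then formed last, under neutral conditions, and C2–H is not activated while fluoride, base and acylation catalyst are present.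

**Further compounds**

F1 | step 10 | (2S,3S)-3-(tert-butyldimethylsilyloxy)-5-[(R)-1-(tert-butyldimethylsilyloxy)ethyl]-2-(1-iodovinyl)-2,3-dihydrobenzofuran (trans; C2 is S only because iodine raises the rank of the vinyl carbon) | C=C(I)[C@H]1Oc2ccc([C@@H](C)O[Si](C)(C)C(C)(C)C)cc2[C@@H]1O[Si](C)(C)C(C)(C)C
F2 | step 5 | 1-[5-[(R)-1-(tert-butyldimethylsilyloxy)ethyl]-2-(triisopropylsilyloxy)phenyl]-3-(trimethylsilyl)prop-2-yn-1-ol, mixture of epimers at C1 | C[Si](C)(C)C#CC(O)c1cc([C@@H](C)O[Si](C)(C)C(C)(C)C)ccc1O[Si](C(C)C)(C(C)C)C(C)C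
F3 | step 5 | 1-[5-[(R)-1-(tert-butyldimethylsilyloxy)ethyl]-2-(triisopropylsilyloxy)phenyl]-3-(trimethylsilyl)prop-2-yn-1-one | C[Si](C)(C)C#CC(=O)c1cc([C@@H](C)O[Si](C)(C)C(C)(C)C)ccc1O[Si](C(C)C)(C(C)C)C(C)C
F4 | step 15 | 2-[(2R,3S)-3-(tert-butyldimethylsilyloxy)-5-[(R)-1-(tert-butyldimethylsilyloxy)ethyl]-2,3-dihydrobenzofuran-2-yl]allyl 4-oxopentanoate | C=C(COC(=O)CCC(C)=O)[C@H]1Oc2ccc([C@@H](C)O[Si](C)(C)C(C)(C)C)cc2[C@@H]1O[Si](C)(C)C(C)(C)C
F5 | step 15 | 2-[(2R,3S)-3-hydroxy-5-[(R)-1-hydroxyethyl]-2,3-dihydrobenzofuran-2-yl]allyl 4-oxopentanoate | C=C(COC(=O)CCC(C)=O)[C@H]1Oc2ccc([C@@H](C)O)cc2[C@@H]1O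
F6 | step 15 | (R)-1-[(2R,3S)-3-[(E)-2-methylbut-2-enoyloxy]-2-[3-(4-oxopentanoyloxy)prop-1-en-2-yl]-2,3-dihydrobenzofuran-5-yl]ethyl (E)-2-methylbut-2-enoate | C=C(COC(=O)CCC(C)=O)[C@H]1Oc2ccc([C@@H](C)OC(=O)/C(C)=C/C)cc2[C@@H]1OC(=O)/C(C)=C/C
F7 | step 15 | (R)-1-[(2R,3S)-2-(3-hydroxyprop-1-en-2-yl)-3-[(E)-2-methylbut-2-enoyloxy]-2,3-dihydrobenzofuran-5-yl]ethyl (E)-2-methylbut-2-enoate | C=C(CO)[C@H]1Oc2ccc([C@@H](C)OC(=O)/C(C)=C/C)cc2[C@@H]1OC(=O)/C(C)=C/C
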